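Numbering follows the target SMILES (C1 exocyclic CH2, O9 hydroxyl, C26 last methyl). Rings: A = C6, C8, C10, C11, C15; B = C3–C6, C15, C16; C = C2–C4, C17, C19–C22; D = C21–C25.
Enabling feature: ring B joins ring A in a trans fusion at C15 and at the quaternary, methyl-bearing C6, and C6 lies next to the oxygenated C8. This pattern is what a 2-methylcyclopentenone leaves after taking a nucleophile at its β-carbon (C15) and an electrophile at its α-carbon (C6).
Cuts: C2=C1 (methylenation), H–C17, C17–C19 (ring C), then C15–C16, C5–C6 and C3=C4 in one operation (ring B). This leaves a ring-A enone, a ring-D methyl ketone and a silicon-activated methyl vinyl ketone.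
Forward order: rings A and D are made separately, ring B is built between them in one flask, and ring C is closed last by hydroboration and intramolecular Suzuki–Miyaura coupling.
Stereochemistry: C11 comes from (R)-4-hydroxycyclopentenone and is relayed to C15, C6 and C8. C25 comes from (S)-pulegone and is relayed to C21 (hydrogenation) and C22 (epimerisation). C17 is set by hydrogen-atom delivery to the convex face of ring C.

Key step: step 16

Remark: the carbinol centre C2 is temporary because C2 ends sp2. The Felkin–Anh epimer (2R) is carried as the single isomer. It is also the epimer that can keep its silyl ether outside ring C.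

Step 1
Reactants: 1 (R)-4-hydroxycyclopent-2-en-1-one
Product: 2 (R)-4-(tert-butyldimethylsilyloxy)cyclopent-2-en-1-one
Conditions: TBSCl, imidazole, CH2Cl2, 0 °C to rt
Reagents that add atoms: tert-butyldimethylsilyl chloride, CC(C)(C)[Si](C)(C)Cl
Why: Standard O-silylation under mild base leaves the carbinol centre untouched and installs the bulky group that steers the next addition.

Step 2
Reactants: 2 (R)-4-(tert-butyldimethylsilyloxy)cyclopent-2-en-1-one
Product: 4 (S)-4-isopropylcyclopent-2-en-1-one, via trans-3-isopropyl-4-silyloxycyclopentanone 3 (not isolated)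
Conditions: i-PrMgCl, CuBr·SMe2 (cat.), THF, –78 °C; aq. work-up; crude, DBU, CH2Cl2, 0 °C, short contact
Reagents that add atoms: isopropylmagnesium chloride, CC(C)[Mg]Cl
Why: Copper-catalysed conjugate addition takes place anti to the silyloxy group and sets C11, and E1cB loss of silanolate through the other enolate re-creates the enone on the far side of the ring.

Step 3
Reactants: 4 (S)-4-isopropylcyclopent-2-en-1-one
Product: 5 (S)-2-iodo-4-isopropylcyclopent-2-en-1-one
Conditions: I2, pyridine, CH2Cl2, 0 °C to rt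
Reagents that add atoms: iodine, II
Why: α-Iodination of an enone by pyridine addition, iodination and elimination (Baylis–Hillman-type sequence) is routine for cyclopentenones and does not touch C11.

Step 4
Reactants: 5 (S)-2-iodo-4-isopropylcyclopent-2-en-1-one
Product: 6 (S)-4-isopropyl-2-methylcyclopent-2-en-1-one
Conditions: MeZnCl, Pd(dppf)Cl2 (cat.), THF, 0 °C to rt
Reagents that add atoms: methylzinc chloride, C[Zn]Cl
Why: Negishi coupling of an α-iodoenone runs without added base, so neither racemisation at the γ-carbon C11 nor migration of the alkene is expected.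

Step 5
Reactants: 7 (1-bromovinyl)trimethylsilane, 8 N-methoxy-N-methylacetamide
Product: 10 3-(trimethylsilyl)but-3-en-2-one, via 1-(trimethylsilyl)vinylmagnesium bromide 9 (not isolated)
Conditions: Mg, THF, reflux; 8, –78 to 0 °C; poured into cold 1 M HCl
Reagents that add atoms: none
Why: Weinreb ketone synthesis stops at the ketone, and the inverse acidic quench keeps the liberated amine from adding to the new enone.

Step 6
Reactants: 11 (S)-pulegone
Product: 13 methyl (5S)-5-methyl-2-(propan-2-ylidene)cyclopentane-1-carboxylate (C1 epimers), via pulegone dibromide 12 (not isolated)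
Conditions: Br2, NaHCO3, Et2O, 0 °C; then NaOMe, MeOH, reflux
Reagents that add atoms: sodium methoxide, [Na+].[O-]C
Why: Favorskii ring contraction of the dibromide, with loss of the second bromide to restore the isopropylidene group, turns the cyclohexanone into ring D and keeps the C25 methyl centre.

Step 7
Reactants: 13 methyl (5S)-5-methyl-2-(propan-2-ylidene)cyclopentane-1-carboxylate
Product: 14 methyl (2S)-2-methyl-5-oxocyclopentane-1-carboxylate
Conditions: O3, CH2Cl2/MeOH, –78 °C; Me2S
Reagents that add atoms: ozone, [O-][O+]=O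
Why: Ozonolysis of the only alkene unmasks the C22 ketone of a β-keto ester, whose labile C21 centre is erased in the next step.

Step 8
Reactants: 14 methyl (2S)-2-methyl-5-oxocyclopentane-1-carboxylate
Product: 15 methyl (5S)-5-methyl-2-(trifluoromethylsulfonyloxy)cyclopent-1-ene-1-carboxylate
Conditions: Tf2O, i-Pr2NEt, CH2Cl2, –78 °C
Reagents that add atoms: triflic anhydride, O=S(=O)(OS(=O)(=O)C(F)(F)F)C(F)(F)F
Why: A β-keto ester enolises only between its two carbonyl groups, so O-triflation gives the C21=C22 enol triflate as one regioisomer.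

Step 9
Reactants: 15 methyl (5S)-5-methyl-2-(trifluoromethylsulfonyloxy)cyclopent-1-ene-1-carboxylate
Product: 17 (6S)-6-methyl-3,4,5,6-tetrahydro-1H-cyclopenta[c]furan-1-one, via hydroxymethyl enoate 16 (not isolated)
Conditions: Bu3SnCH2OH, Pd(PPh3)4 (cat.), LiCl, dioxane, 100 °C; then CSA (cat.), rt
Reagents that add atoms: (tributylstannyl)methanol, CCCC[Sn](CCCC)(CCCC)CO
Why: Stille coupling puts C2 on C22 as a hydroxymethyl group held cis to the ester by the ring alkene, so lactonisation follows and differentiates C2 (CH2O) from C20 (C=O).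

Step 10
Reactants: 17 (6S)-6-methyl-3,4,5,6-tetrahydro-1H-cyclopenta[c]furan-1-one
Product: 18 (3aR,6S,6aS)-6-methylhexahydro-1H-cyclopenta[c]furan-1-one
Conditions: H2 (70 bar), Rh/Al2O3, EtOAc, rt
Reagents that add atoms: none
Why: Heterogeneous syn hydrogenation of the flat tetrasubstituted butenolide occurs on the face opposite the C26 methyl group, which places C20 cis to C26 (sets C21) and gives the all-cis lactone.

Step 11
Reactants: 18 (3aR,6S,6aS)-6-methylhexahydro-1H-cyclopenta[c]furan-1-one
Product: 19 (3aR,6S,6aS)-6-methylhexahydro-1H-cyclopenta[c]furan-1-ol (anomers)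
Conditions: DIBAL-H (1.1 equiv), CH2Cl2, –78 °C; Rochelle salt
Reagents that add atoms: none
Why: Partial reduction of a γ-lactone stops at the lactol because the tetrahedral aluminium alkoxide is stable at low temperature.

Step 12
Reactants: 19 (3aR,6S,6aS)-6-methylhexahydro-1H-cyclopenta[c]furan-1-ol
Product: 20 [(1R,2S,3S)-3-methyl-2-vinylcyclopentyl]methanol
Conditions: Ph3PCH3Br, KOt-Bu (excess ylide), THF, –20 to 0 °C
Reagents that add atoms: methyltriphenylphosphonium bromide, C[P+](c1ccccc1)(c1ccccc1)c1ccccc1.[Br-]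
Why: Wittig methylenation of the open hydroxy aldehyde form adds C19, and excess reactive ylide at low temperature should trap the aldehyde before C21 can enolise.

Step 13
Reactants: 20 [(1R,2S,3S)-3-methyl-2-vinylcyclopentyl]methanol
Product: 22 (1S,2S,3S)-3-methyl-2-vinylcyclopentane-1-carbaldehyde, via all-cis aldehyde 21 (not isolated)
Conditions: Dess–Martin periodinane, NaHCO3, CH2Cl2, 0 °C; wash; crude, DBU (cat.), CH2Cl2, rt
Reagents that add atoms: none
Why: Dess–Martin oxidation is followed by base epimerisation of the only acidic centre, C22, which relieves the all-cis crowding and puts the formyl group trans to the vinyl group as in the target.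

Step 14
Reactants: 22 (1S,2S,3S)-3-methyl-2-vinylcyclopentane-1-carbaldehyde
Product: 24 (1R)-1-hydroxy-1-[(1S,2S,3S)-3-methyl-2-vinylcyclopentyl]propan-2-one, via enol ether carbinol 23 (not isolated)
Conditions: ethyl vinyl ether, t-BuLi, THF, –78 to 0 °C; 22, –78 °C; then 1 M HCl, THF, 0 °C
Reagents that add atoms: ethyl vinyl ether, C=COCC; water, O
Why: 1-Ethoxyvinyllithium serves as an acetyl anion equivalent and adds in the Felkin–Anh sense (C21 as the large group) to give the 2R carbinol, and mild acid hydrolysis of the enol ether reveals the methyl ketone.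

Step 15
Reactants: 24 (1R)-1-hydroxy-1-[(1S,2S,3S)-3-methyl-2-vinylcyclopentyl]propan-2-one
Product: 25 (1R)-1-[(1S,2S,3S)-3-methyl-2-vinylcyclopentyl]-1-(triethylsilyloxy)propan-2-one
Conditions: TESCl, imidazole, DMF, 0 °C
Reagents that add atoms: chlorotriethylsilane, CC[Si](Cl)(CC)CC
Why: O-silylation gives a non-chelating ether that shields C2–H and can later be removed in the presence of a TBS ether.

Step 16
Reactants: 25 (1R)-1-[(1S,2S,3S)-3-methyl-2-vinylcyclopentyl]-1-(triethylsilyloxy)propan-2-one, 6 (S)-4-isopropyl-2-methylcyclopent-2-en-1-one, 10 3-(trimethylsilyl)but-3-en-2-one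
Product: 30 trans-hydrindenone bearing the C4 acetyl group and the C2/ring-D arm on C3, via lithium enolate 26 (not isolated), via C6 lithium enolate 27 (not isolated), via C4 silyl enolate 28 (not isolated), via beta-silyl alkoxide 29 (not isolated)
Conditions: LDA (1.05 equiv), THF, –78 °C; 6, –78 to –20 °C; 10, –78 °C to rt; aq. work-up
Reagents that add atoms: none
Why: Proposed new method: LDA removes a C16 proton of 25 (C2–H is shielded by the silyl ether and ring D), enolate 26 adds to C15 of 6, the tetrasubstituted C6 enolate 27 released in this way adds to the CH2 terminus (C5) of 10, and the silicon-stabilised C4 enolate 28 attacks the C3 ketone to give the β-silyl alkoxide 29, which loses Me3SiO– in a Peterson elimination and leaves the C3=C4 alkene. The closest known reaction types are the Michael–Michael–ring-closure cascades of ketone enolates with 2-methylcyclopentenone that end in an intramolecular Wittig reaction, the interception of conjugate-addition enolates by α-silyl vinyl ketones, and the Peterson olefination of α-silyl carbonyl enolates; untested are the α-silyloxy methyl ketone as donor and the Peterson reaction as terminator. Ring B closes by a 6-(enolexo)-exo-trig aldol addition of C4 to C3. C15 is set by attack anti to the C11 isopropyl group, and C6 by alkylation of 27 anti to the fresh C16 arm on the neighbouring carbon, which makes the A/B fusion trans. The step needs 1,4- instead of 1,2-addition (the tertiary 1,2-aldolate forms reversibly and should drain into the 1,4-adduct on warming to –20 °C), enolates that keep their position (aprotic medium, low temperature, exact stoichiometry) and closure on C3 instead of C8. The silyl group secures the last point, since it holds the charge at C4, from where C8 could be reached only through a four-membered ring, suppresses oligomerisation of the acceptor and the C18 enolate that a Robinson closure would need, and makes the closure irreversible.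

Step 17
Reactants: 30 trans-hydrindenone bearing the C4 acetyl group and the C2/ring-D arm on C3
Product: 31 C8 alcohol (8R)
Conditions: NaBH4, MeOH/CH2Cl2 1:1, –78 °C
Reagents that add atoms: none
Why: At low temperature borohydride reduces a saturated cyclopentanone ahead of a hindered conjugated ketone, and hydride arrives on the face opposite the angular C7 methyl group (as with 17-keto steroids), which places O9 cis to C7.

Step 18
Reactants: 31 C8 alcohol (8R)
Product: 32 C8 TBS ether
Conditions: TBSOTf, 2,6-lutidine, CH2Cl2, 0 °C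
Reagents that add atoms: tert-butyldimethylsilyl triflate, CC(C)(C)[Si](C)(C)OS(=O)(=O)C(F)(F)F
Why: The silyl triflate protects even a neopentyl secondary alcohol, and the TBS ether is more robust than the TES ether at C2.

Step 19
Reactants: 32 C8 TBS ether
Product: 33 dienyl triflate (C17 enol triflate)
Conditions: KHMDS, THF, –78 °C; PhNTf2, –78 to 0 °C; aq. work-up
Reagents that add atoms: N-phenylbis(trifluoromethanesulfonimide), O=S(=O)(N(c1ccccc1)S(=O)(=O)C(F)(F)F)C(F)(F)F
Why: Kinetic deprotonation of an enone takes place at the α′ methyl group (C18), and O-triflation of this cross-conjugated enolate turns C17 into an sp2 electrophile.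

Step 20
Reactants: 33 dienyl triflate (C17 enol triflate)
Product: 35 tetracyclic diene with exocyclic C17=C18 methylene, via C19 alkylborane 34 (not isolated)
Conditions: 9-BBN, THF, rt; then slow addition to Pd(dppf)Cl2 (cat.), AsPh3 (cat.), Cs2CO3, DMF/THF/H2O, 50 °C, high dilution
Reagents that add atoms: none
Why: 9-BBN hydroborates only the monosubstituted C19=C20 alkene, and the intramolecular B-alkyl Suzuki–Miyaura coupling joins C19 to C17 and closes ring C, helped by the cis placement of both arms on C3=C4.

Step 21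
Reactants: 35 tetracyclic diene with exocyclic C17=C18 methylene
Product: 36 tetracycle with the C17 methyl stereocentre (17S)
Conditions: Mn(dpm)3 (cat.), PhSiH3, t-BuOOH, i-PrOH, rt, argon
Reagents that add atoms: none
Why: Metal-hydride hydrogen-atom-transfer hydrogenation adds H to the terminal C18, and the resulting C17 allyl radical should be quenched at its less hindered terminus C17 from the face of ring C turned away from the C20–C22 bridge. This gives the epimer that keeps H-17 rather than C18 in the alkene plane facing C2 (least A1,3 strain), which is the more stable product that such radical hydrogenations favour.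

Step 22
Reactants: 36 tetracycle with the C17 methyl stereocentre (17S)
Product: 37 C2 allylic alcohol
Conditions: HF·pyridine, pyridine, THF, 0 °C
Reagents that add atoms: none
Why: Buffered fluoride cleaves a TES ether much faster than a neopentyl TBS ether and is too weakly acidic to ionise the allylic C2–O bond.

Step 23
Reactants: 37 C2 allylic alcohol
Product: 38 C2 enone
Conditions: Dess–Martin periodinane, NaHCO3, CH2Cl2, 0 °C to rt
Reagents that add atoms: none
Why: Dess–Martin oxidation is neutral and fast for hindered secondary alcohols, so the α-centre C22 and the γ-centre C17 are not exposed to base.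

Step 24
Reactants: 38 C2 enone
Product: 40 CNP0544018.1, via beta-hydroxysilane 39 (not isolated)
Conditions: TMSCH2Li, CeCl3, THF, –78 to 0 °C; then 48% aq. HF, MeCN, rt
Reagents that add atoms: (trimethylsilyl)methyllithium, [Li]C[Si](C)(C)C
Why: In this Peterson olefination the small, weakly basic organocerium reagent adds 1,2 to the hindered, enolisable ketone without epimerising C22, and aqueous HF then triggers the elimination to C2=C1 and removes the C8 TBS group in the same operation.

Compound list
1 | (R)-4-hydroxycyclopent-2-en-1-one | O=C1C=C[C@H](O)C1 | starting material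
2 | (R)-4-(tert-butyldimethylsilyloxy)cyclopent-2-en-1-one | O=C1C=C[C@H](O[Si](C)(C)C(C)(C)C)C1 | intermediate
3 | (3S,4R)-4-(tert-butyldimethylsilyloxy)-3-isopropylcyclopentan-1-one | O=C1C[C@@H](C(C)C)[C@H](O[Si](C)(C)C(C)(C)C)C1 | intermediate
4 | (S)-4-isopropylcyclopent-2-en-1-one | O=C1C=C[C@H](C(C)C)C1 | intermediate
5 | (S)-2-iodo-4-isopropylcyclopent-2-en-1-one | O=C1C(I)=C[C@H](C(C)C)C1 | intermediate
6 | (S)-4-isopropyl-2-methylcyclopent-2-en-1-one | CC1=C[C@H](C(C)C)CC1=O | intermediate
7 | (1-bromovinyl)trimethylsilane | C=C(Br)[Si](C)(C)C | starting material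
8 | N-methoxy-N-methylacetamide | CC(=O)N(C)OC | starting material
9 | [1-(trimethylsilyl)vinyl]magnesium bromide | C=C([Mg]Br)[Si](C)(C)C | intermediate
10 | 3-(trimethylsilyl)but-3-en-2-one | CC(=O)C(=C)[Si](C)(C)C | intermediate
11 | (S)-pulegone | C[C@H]1CCC(=C(C)C)C(=O)C1 | starting material
12 | (5S)-2-bromo-2-(2-bromopropan-2-yl)-5-methylcyclohexan-1-one (C2 epimers) | C[C@H]1CCC(Br)(C(C)(C)Br)C(=O)C1 | intermediate
13 | methyl (5S)-5-methyl-2-(propan-2-ylidene)cyclopentane-1-carboxylate (C1 epimers) | COC(=O)C1[C@@H](C)CCC1=C(C)C | intermediate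
14 | methyl (2S)-2-methyl-5-oxocyclopentane-1-carboxylate (C1 labile) | COC(=O)C1[C@@H](C)CCC1=O | intermediate
15 | methyl (5S)-5-methyl-2-(trifluoromethylsulfonyloxy)cyclopent-1-ene-1-carboxylate | COC(=O)C1=C(OS(=O)(=O)C(F)(F)F)CC[C@@H]1C | intermediate
16 | methyl (5S)-2-(hydroxymethyl)-5-methylcyclopent-1-ene-1-carboxylate | COC(=O)C1=C(CO)CC[C@@H]1C | intermediate
17 | (6S)-6-methyl-3,4,5,6-tetrahydro-1H-cyclopenta[c]furan-1-one | O=C1OCC2=C1[C@@H](C)CC2 | intermediate
18 | (3aR,6S,6aS)-6-methylhexahydro-1H-cyclopenta[c]furan-1-one (all-cis) | O=C1OC[C@@H]2CC[C@H](C)[C@H]12 | intermediate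
19 | (3aR,6S,6aS)-6-methylhexahydro-1H-cyclopenta[c]furan-1-ol (anomers) | OC1OC[C@@H]2CC[C@H](C)[C@H]12 | intermediate
20 | [(1R,2S,3S)-3-methyl-2-vinylcyclopentyl]methanol (all-cis) | OC[C@@H]1CC[C@H](C)[C@@H]1C=C | intermediate
21 | (1R,2S,3S)-3-methyl-2-vinylcyclopentane-1-carbaldehyde (all-cis) | O=C[C@@H]1CC[C@H](C)[C@@H]1C=C | intermediate
22 | (1S,2S,3S)-3-methyl-2-vinylcyclopentane-1-carbaldehyde (CHO trans to vinyl, vinyl cis to methyl) | O=C[C@H]1CC[C@H](C)[C@@H]1C=C | intermediate
23 | (1R)-2-ethoxy-1-[(1S,2S,3S)-3-methyl-2-vinylcyclopentyl]prop-2-en-1-ol | C=C(OCC)[C@H](O)[C@H]1CC[C@H](C)[C@@H]1C=C | intermediate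
24 | (1R)-1-hydroxy-1-[(1S,2S,3S)-3-methyl-2-vinylcyclopentyl]propan-2-one | CC(=O)[C@H](O)[C@H]1CC[C@H](C)[C@@H]1C=C | intermediate
25 | (1R)-1-[(1S,2S,3S)-3-methyl-2-vinylcyclopentyl]-1-(triethylsilyloxy)propan-2-one | CC(=O)[C@H](O[Si](CC)(CC)CC)[C@H]1CC[C@H](C)[C@@H]1C=C | intermediate
26 | kinetic (C16) lithium enolate of 25 | C=C(O[Li])[C@H](O[Si](CC)(CC)CC)[C@H]1CC[C@H](C)[C@@H]1C=C | intermediate
27 | first Michael adduct, C6=C8 lithium enolate (C16 arm trans to isopropyl) | CC[Si](CC)(CC)O[C@H]([C@H]1CC[C@H](C)[C@@H]1C=C)C(=O)C[C@H]2[C@H](C(C)C)CC(O[Li])=C2C | intermediate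
28 | second Michael adduct, C4-silylated C4=C17 lithium enolate (C5 trans to C16 arm) | CC[Si](CC)(CC)O[C@H]([C@H]1CC[C@H](C)[C@@H]1C=C)C(=O)C[C@H]2[C@H](C(C)C)CC(=O)[C@]2(C)CC(=C(C)O[Li])[Si](C)(C)C | intermediate
29 | ring-B aldolate, C3 lithium alkoxide with TMS and acetyl on C4 (C3, C4 undefined) | CC[Si](CC)(CC)O[C@H]([C@H]1CC[C@H](C)[C@@H]1C=C)C2(O[Li])C[C@H]3[C@H](C(C)C)CC(=O)[C@]3(C)CC2(C(C)=O)[Si](C)(C)C | intermediate
30 | trans-hydrindenone: C8 ketone, C3=C4, acetyl (C17, C18) on C4, (2R)-CH(OTES) carrying ring D (C21 vinyl) on C3; 6R,11S,15S,21S,22S,25S | CC[Si](CC)(CC)O[C@H]([C@H]1CC[C@H](C)[C@@H]1C=C)C2=C(C[C@@]3(C)C(=O)C[C@@H](C(C)C)[C@@H]3C2)C(C)=O | intermediate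
31 | as 30 with (8R)-hydroxyl, OH cis to C7 methyl | CC[Si](CC)(CC)O[C@H]([C@H]1CC[C@H](C)[C@@H]1C=C)C2=C(C[C@@]3(C)[C@H](O)C[C@@H](C(C)C)[C@@H]3C2)C(C)=O | intermediate
32 | as 31 with C8 OTBS | CC[Si](CC)(CC)O[C@H]([C@H]1CC[C@H](C)[C@@H]1C=C)C2=C(C[C@@]3(C)[C@H](O[Si](C)(C)C(C)(C)C)C[C@@H](C(C)C)[C@@H]3C2)C(C)=O | intermediate
33 | as 32 with C17(OTf)=C18H2 in place of the acetyl group | CC[Si](CC)(CC)O[C@H]([C@H]1CC[C@H](C)[C@@H]1C=C)C2=C(C[C@@]3(C)[C@H](O[Si](C)(C)C(C)(C)C)C[C@@H](C(C)C)[C@@H]3C2)C(=C)OS(=O)(=O)C(F)(F)F | intermediate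
34 | as 33 with C21–CH2CH2–(9-BBN) in place of the vinyl group | CC[Si](CC)(CC)O[C@H]([C@H]1CC[C@H](C)[C@@H]1CCB1C2CCCC1CCC2)C2=C(C[C@@]3(C)[C@H](O[Si](C)(C)C(C)(C)C)C[C@@H](C(C)C)[C@@H]3C2)C(=C)OS(=O)(=O)C(F)(F)F | intermediate
35 | tetracycle (rings A–D): (2R)-OTES, C8 OTBS, C3=C4, exocyclic C17=C18H2 | CC[Si](CC)(CC)O[C@H]1C2=C(C[C@@]3(C)[C@H](O[Si](C)(C)C(C)(C)C)C[C@@H](C(C)C)[C@@H]3C2)C(=C)CC[C@@H]2[C@@H]1CC[C@@H]2C | intermediate
36 | as 35 with (17S)-CH(CH3) | CC[Si](CC)(CC)O[C@H]1C2=C(C[C@@]3(C)[C@H](O[Si](C)(C)C(C)(C)C)C[C@@H](C(C)C)[C@@H]3C2)[C@@H](C)CC[C@@H]2[C@@H]1CC[C@@H]2C | intermediate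
37 | as 36 with free (2R)-hydroxyl | O[C@H]1C2=C(C[C@@]3(C)[C@H](O[Si](C)(C)C(C)(C)C)C[C@@H](C(C)C)[C@@H]3C2)[C@@H](C)CC[C@@H]2[C@@H]1CC[C@@H]2C | intermediate
38 | C2 ketone conjugated with C3=C4, C8 OTBS | O=C1C2=C(C[C@@]3(C)[C@H](O[Si](C)(C)C(C)(C)C)C[C@@H](C(C)C)[C@@H]3C2)[C@@H](C)CC[C@@H]2[C@@H]1CC[C@@H]2C | intermediate
39 | C2 tertiary carbinol bearing CH2SiMe3 (C2 undefined), C8 OTBS | C[Si](C)(C)CC1(O)C2=C(C[C@@]3(C)[C@H](O[Si](C)(C)C(C)(C)C)C[C@@H](C(C)C)[C@@H]3C2)[C@@H](C)CC[C@@H]2[C@@H]1CC[C@@H]2C | intermediate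
40 | CNP0544018.1 (6R,8R,11S,15S,17S,21S,22S,25S in SMILES numbering) | C=C1C2=C(C[C@@]3(C)[C@H](O)C[C@@H](C(C)C)[C@@H]3C2)[C@@H](C)CC[C@@H]2[C@@H]1CC[C@@H]2C | target

Total step count: 24.
Longest linear sequence: 19 steps (steps 6–15, 16, 17–24, from (S)-pulegone).

Steps most likely to fail

Step 16.
- What may go wrong: 1,2-addition or simple proton transfer from the enone to enolate 26 may compete. The enolates 27 and 28 may change position before they are trapped. The aldol closure on the hindered C3 ketone may be too slow.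
- Fallback, from 25 (with 6) back to 30: the same three bonds are made one at a time with isolated intermediates and known reactions.
- LDA and TMSCl convert 25 into the kinetic trimethylsilyl enol ether F1.
- A Mukaiyama–Michael addition of F1 to 6 under silyl-transfer catalysis (TMSNTf2 or a trityl salt, CH2Cl2, –78 °C) gives the C6 trimethylsilyl enol ether F2, with C15 again set anti to the isopropyl group.
- MeLi releases the amine-free lithium enolate 27 from F2. This enolate is added to 3-(diethoxyphosphoryl)but-3-en-2-one F3, which is made from diethyl (2-oxopropyl)phosphonate and paraformaldehyde. The product is the β-ketophosphonate F4.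
- LiCl and DBU in MeCN then close ring B by an intramolecular Horner–Wadsworth–Emmons olefination of the C3 ketone. In this reaction the anion can sit only at C4, and the product is 30.

Step 20.
- What may go wrong: strain in the eight-membered transition state may let intermolecular coupling, protodeboronation or β-hydride elimination overtake ring closure.
- Fallback, from 32 back to 36: ring C is closed by carbonyl coupling instead of cross-coupling.
- Hydroboration of 32 with 9-BBN and NaBO3 oxidation gives the primary C19 alcohol F5.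
- Dess–Martin oxidation gives the keto aldehyde F6.
- A McMurry coupling (TiCl3·DME, Zn–Cu, DME, reflux, slow addition) joins C17 and C19 to give the endocyclic C17=C19 diene F7.
- Under the conditions of step 21, F7 takes up a hydrogen atom at C19. This passes through the same C17 allyl radical and leads to 36.

Step 21.
- What may go wrong: hydrogen-atom delivery to the C3 terminus of the allyl radical would move the alkene to C4=C17, and facial selectivity at C17 may be poor.
- Fallback, from 35 back to 38: C17 is placed under thermodynamic control as the γ-carbon of the C2 enone.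
- Buffered HF·pyridine removes the TES group of 35 to give the dienol F8.
- Dess–Martin oxidation gives the linear dienone F9.
- Hydrogenation with Wilkinson's catalyst saturates only the 1,1-disubstituted C17=C18 alkene. This gives 38 together with its C17 epimer F10.
- DBU in toluene equilibrates F10 through the extended enolate towards 38, the epimer that keeps H-17 in the alkene plane.

Further compounds
F1 | step 16 | kinetic trimethylsilyl enol ether of 25 | C=C(O[Si](C)(C)C)[C@H](O[Si](CC)(CC)CC)[C@H]1CC[C@H](C)[C@@H]1C=C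
F2 | step 16 | Mukaiyama–Michael adduct, C6=C8 trimethylsilyl enol ether | CC[Si](CC)(CC)O[C@H]([C@H]1CC[C@H](C)[C@@H]1C=C)C(=O)C[C@H]2[C@H](C(C)C)CC(O[Si](C)(C)C)=C2C
F3 | step 16 | 3-(diethoxyphosphoryl)but-3-en-2-one | C=C(C(C)=O)P(=O)(OCC)OCC
F4 | step 16 | triketone with diethyl phosphonate on C4 (C4 undefined) | CC[Si](CC)(CC)O[C@H]([C@H]1CC[C@H](C)[C@@H]1C=C)C(=O)C[C@H]2[C@H](C(C)C)CC(=O)[C@]2(C)CC(C(C)=O)P(=O)(OCC)OCC
F5 | step 20 | as 32 with C21–CH2CH2OH in place of the vinyl group | CC[Si](CC)(CC)O[C@H]([C@H]1CC[C@H](C)[C@@H]1CCO)C2=C(C[C@@]3(C)[C@H](O[Si](C)(C)C(C)(C)C)C[C@@H](C(C)C)[C@@H]3C2)C(C)=O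
F6 | step 20 | as 32 with C21–CH2CHO in place of the vinyl group | CC[Si](CC)(CC)O[C@H]([C@H]1CC[C@H](C)[C@@H]1CC=O)C2=C(C[C@@]3(C)[C@H](O[Si](C)(C)C(C)(C)C)C[C@@H](C(C)C)[C@@H]3C2)C(C)=O
F7 | step 20 | tetracycle with endocyclic C17=C19 alkene (ring bonds cis) | CC[Si](CC)(CC)O[C@H]1C2=C(C[C@@]3(C)[C@H](O[Si](C)(C)C(C)(C)C)C[C@@H](C(C)C)[C@@H]3C2)/C(C)=C\C[C@@H]2[C@@H]1CC[C@@H]2C
F8 | step 21 | as 35 with free (2R)-hydroxyl | O[C@H]1C2=C(C[C@@]3(C)[C@H](O[Si](C)(C)C(C)(C)C)C[C@@H](C(C)C)[C@@H]3C2)C(=C)CC[C@@H]2[C@@H]1CC[C@@H]2C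
F9 | step 21 | dienone C2=O, C3=C4, C17=C18H2 | O=C1C2=C(C[C@@]3(C)[C@H](O[Si](C)(C)C(C)(C)C)C[C@@H](C(C)C)[C@@H]3C2)C(=C)CC[C@@H]2[C@@H]1CC[C@@H]2C
F10 | step 21 | C17 epimer of 38 | O=C1C2=C(C[C@@]3(C)[C@H](O[Si](C)(C)C(C)(C)C)C[C@@H](C(C)C)[C@@H]3C2)[C@H](C)CC[C@@H]2[C@@H]1CC[C@@H]2C
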